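You charge 1.0 M of solid substrate into a solution that saturates at 0.16 M, along with 1.30 M of partner, so by charge the solid substrate is the limiting reagent, and its ledger is what you should watch.

solid substrate 1.0 M; partner 1.30 M; time 2.5 d

    target ⇌ isomer of the product (K1 = 0.48, k1 = 0.00587 h⁻¹)
    solid substrate ⇌ dissolved substrate, rate k2*(cs2 - [dissolved substrate]) while solid is left; crystals form when [dissolved substrate] > cs2 (cs2 = 0.16 M, k2 = 0.0432 h⁻¹)
    dissolved substrate + partner → target (k3 = 0.0231 M⁻¹ h⁻¹)
    partner → decomposed reagent (k4 = 0.00745 h⁻¹)
    2 solid substrate → self-condensation product (k5 = 0.0410 M⁻¹ h⁻¹)

- target at 2.5 d, in percent of the solid substrate charged
- concentration of dissolved substrate in solution at 2.5 d, in percent of saturation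

- a species is counted by the solid substrate in it: one self-condensation product counts as two
- for a step with 2 of a species take k times the square, and two of it per event
- given per volume of solution although it is solid: solid substrate
- at the start none of the solid substrate is in solution
- dissolved substrate means what is dissolved; the solid is not counted in it
- run time (flask): 2.5 d

While any solid is left, dissolution depends on how far the solution stands below saturation, not on how much solid there is. So freeze the partner. Its half-life by decay alone, 3.9 d, is longer than the run, so take its mid-run value by that decay, 1.04 M. The holding level, the concentration c(dissolved substrate) at which dissolution equals use by partner (a quasi-steady state), is then 0.103 M, which is 64.4 % of saturation. The solid charged does not enter it. The solution approaches this level with a time constant of 14.9 h, shorter than the run.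

Now the books. The first entry is the solution, at 0.103 M. The second is what partner has taken: 0.00247 M h⁻¹ over the run less that delay gives 0.111 M. Forward isomerisation moves about 0.0148 M of this, which leaves 0.0967 M of target, so I reckon y at 9.67 %. Self-condensation product and leftover solid share the remaining 0.786 M. Condensation by itself would leave 0.169 M of solid and so take 0.831 M, more than that remainder. So condensation must take less than that figure here, and I do not reckon closely what solid remains. Watch that solid: the holding level is reckoned for a solution with solid still present.

The forecast gives 9.2 % and 67 %, reasoning that “dissolved substrate keeps climbing towards a quasi-steady level”. Its target stands below mine and its saturation above.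

The flask gives 9.18 % and 67.2 %, with 9.38 % of the charge still solid and 69.5 % in self-condensation product. Dissolved substrate is still being made 1.23 times faster than it is used up. With all else held, y has moved by 5 points at 0.648 M and at 2.20 M of solid substrate, so at those charges the forecast's y stands that far off. Take the neighbour charged with 2.5 M of solid substrate: the holding level contains partner and not the solid charged, so in the reckoning 0.103 M and the 0.0967 M of target carry over, and over the larger charge they give 3.87 %. That neighbour reads 3.67 %, with dissolved substrate at 0.107 M and 4.96 % of its charge still solid.

Its constants belong to no real substance; no experiment stands behind them.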